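**Retrosynthetic overview**
1. Target ⇐ esterification of the 8β‑hydroxy germacranolide with the preformed (2S,3R)-epoxy acid; the germacranolide ⇐ CrCl2-mediated intramolecular allylation/lactonisation (C6–C7 bond) of a seco Z‑enal / 2‑(bromomethyl)enoate.
2. Seco chain: enal from a Z‑Weinreb amide, allyl bromide from an allylsilane, C1–C10 oxirane by Shi epoxidation before ring closure.
3. C8–O by proline-catalysed α‑aminoxylation / Horner–Wadsworth–Emmons olefination of an aldehyde obtained by cutting the geranyl terminus.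
4. C3 stereocentre, 4Z alkene and C6 carbonyl from an enantioselective phase-transfer γ‑alkylation of 4‑methylfuran‑2(5H)‑one with geranyl bromide (new reaction), then lactone opening.
5. Ring order: C1–C10 oxirane → ten-membered carbocycle and γ‑lactone in one step → side-chain oxirane attached preformed.

Assumption: the SMILES is taken at face value (1R,3S,6R,7R,8R,10R, 4Z; (2R)-2-methylbutanoate; (2S,3R)-2,3-dimethyloxirane-2-carboxylate with cis methyl groups); ring locants and α/β labels follow germacrane numbering, and all numbered starting materials are commercial.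

**Step 1**
Reactants: 1 4-methylfuran-2(5H)-one (1.5 equiv); 2 geranyl bromide
Product: 3 (S)-5-[(2E)-3,7-dimethylocta-2,6-dien-1-yl]-4-methylfuran-2(5H)-one
Conditions: N-(9-anthracenylmethyl)cinchonidinium bromide (free 9-OH, 10 mol%), Cs2CO3 (solid), toluene/CHCl3, −30 °C
Reagents that add atoms: none
Why: Proposed new method: enantioselective phase-transfer vinylogous (γ) alkylation of a butenolide. Cs2CO3 forms the aromatic 2-furanolate at the solid–liquid interface; the ammonium ion pairs with it and its 9-OH hydrogen-bonds the oxido group, which blocks O and C3 and one face, so the allylic bromide attacks C5 by SN2 and sets C3 of the target as S. The closest known reactions are cinchona phase-transfer alkylations of glycine Schiff bases and organocatalytic vinylogous additions/allylic alkylations of butenolides. The sense of induction must be found by experiment; the cinchoninium pseudo-enantiomer is used if it is opposite. Weak base, low temperature and excess 1 limit racemisation and dialkylation.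

**Step 2**
Reactants: 3 (S)-5-geranyl-4-methylfuran-2(5H)-one
Product: 4 (2Z,4S,6E)-4-hydroxy-N-methoxy-N,3,7,11-tetramethyldodeca-2,6,10-trienamide
Conditions: MeNH(OMe), AlMe3, CH2Cl2, 0 °C
Reagents that add atoms: N,O-dimethylhydroxylamine (CNOC)
Why: Weinreb aminolysis of the lactone by the aluminium amide; the ring fixes the Z geometry, the weakly basic reagent leaves C3 untouched, and the amide is a latent aldehyde that later can be reduced beside esters.

**Step 3**
Reactants: 5 tiglic acid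
Product: 6 (R)-2-methylbutanoic acid
Conditions: H2 (4 atm), Ru(OAc)2[(R)-H8-BINAP] (0.5 mol%), MeOH, rt
Reagents that add atoms: none
Why: Noyori-type asymmetric hydrogenation of an α,β-unsaturated acid; the (R)-ligand gives the (R)-acid (about 97% ee).

**Step 4**
Reactants: 4 hydroxy Weinreb amide; 6 (R)-2-methylbutanoic acid
Product: 7 (2Z,4S,6E)-1-[methoxy(methyl)amino]-3,7,11-trimethyl-1-oxododeca-2,6,10-trien-4-yl (2R)-2-methylbutanoate
Conditions: DCC, DMAP (cat.), CH2Cl2, 0 °C
Reagents that add atoms: none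
Why: Steglich esterification installs the final C3 ester at once and prevents relactonisation; no stereocentre is touched.

**Step 5**
Reactants: 7 trienyl ester
Product: 9 (2Z,4S,6E)-1-[methoxy(methyl)amino]-3,7-dimethyl-1,10-dioxodeca-2,6-dien-4-yl (2R)-2-methylbutanoate, via terminal epoxide 8 (not isolated)
Conditions: mCPBA (1.0 equiv), CH2Cl2, −20 °C; then H5IO6, THF/H2O, 0 °C
Reagents that add atoms: mCPBA (OOC(=O)c1cccc(Cl)c1); water (O)
Why: Prilezhaev epoxidation prefers the unhindered, most electron-rich isopropylidene alkene; the inner alkene is slowed by the homoallylic acyloxy group and the enamide is inert (expected about 5:1, minor isomer removed). Periodic acid then cleaves the epoxide to the aldehyde and acetone.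

**Step 6**
Reactants: 10 trimethyl phosphonoacetate; 11 (iodomethyl)trimethylsilane
Product: 12 methyl 2-(dimethoxyphosphoryl)-3-(trimethylsilyl)propanoate
Conditions: NaH, DME, 0 → 70 °C
Reagents that add atoms: none
Why: SN2 C-alkylation of the phosphonoacetate anion; the racemic centre disappears in step 7.

**Step 7**
Reactants: 9 aldehyde; 12 silyl phosphonate
Product: 14 methyl (2Z,4R,6E,9S,10Z)-4-(anilinooxy)-12-[methoxy(methyl)amino]-6,10-dimethyl-9-{[(2R)-2-methylbutanoyl]oxy}-12-oxo-2-[(trimethylsilyl)methyl]dodeca-2,6,10-trienoate, via alpha-aminoxy aldehyde 13 (not isolated)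
Conditions: L-proline (20 mol%), PhNO (1.0 equiv), DMSO, rt; then 12, LiCl, DBU, MeCN, 0 °C
Reagents that add atoms: nitrosobenzene (O=Nc1ccccc1)
Why: Proline-catalysed α-aminoxylation (enamine attacks the O of PhNO in the hydrogen-bonded transition state; L-proline gives R at C8), trapped at once by Masamune–Roush Horner–Wadsworth–Emmons olefination; the major isomer has the ester trans to C8.

**Step 8**
Reactants: 14 anilinooxy ester
Product: 15 methyl (2Z,4R,6E,9S,10Z)-4-hydroxy-12-[methoxy(methyl)amino]-6,10-dimethyl-9-{[(2R)-2-methylbutanoyl]oxy}-12-oxo-2-[(trimethylsilyl)methyl]dodeca-2,6,10-trienoate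
Conditions: Cu(OAc)2·H2O (30 mol%), MeOH, rt
Reagents that add atoms: none
Why: Copper-mediated N–O cleavage frees the C8 hydroxyl without reducing the γ-oxygenated enoate; any minor olefin isomer lactonises and is separated.

**Step 9**
Reactants: 15 γ-hydroxy ester
Product: 16 methyl (2Z,4R,6E,9S,10Z)-4-[(tert-butyldimethylsilyl)oxy]-12-[methoxy(methyl)amino]-6,10-dimethyl-9-{[(2R)-2-methylbutanoyl]oxy}-12-oxo-2-[(trimethylsilyl)methyl]dodeca-2,6,10-trienoate
Conditions: TBSCl, imidazole, DMF, rt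
Reagents that add atoms: tert-butyldimethylsilyl chloride (CC(C)(C)[Si](C)(C)Cl)
Why: Silylation; a silyl ether is needed at C8 because an acyloxy group there would be expelled by 1,4-elimination from the allylchromium of step 13, and a free hydroxyl would displace the allylic bromide of step 12.

**Step 10**
Reactants: 16 silyl ether
Product: 17 methyl (2Z,4R,6R,7R,9S,10Z)-4-[(tert-butyldimethylsilyl)oxy]-6,7-epoxy-12-[methoxy(methyl)amino]-6,10-dimethyl-9-{[(2R)-2-methylbutanoyl]oxy}-12-oxo-2-[(trimethylsilyl)methyl]dodeca-2,10-dienoate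
Conditions: D-fructose-derived Shi ketone (30 mol%), Oxone (2KHSO5·KHSO4·K2SO4), K2CO3, Bu4NHSO4, MeCN/DMM/aq. Na2B4O7 buffer (pH 10.5), 0 °C
Reagents that add atoms: potassium peroxymonosulfate ([K+].[O-]S(=O)(=O)OO)
Why: Shi epoxidation of the only electron-rich alkene (the enamide and enoate alkenes are inert); the spiro transition state of the D-fructose ketone gives the (R,R)-epoxide of an E-trisubstituted alkene, i.e. 1R,10R of the target. It also removes the alkene that would compete in step 12 and undergo ene cyclisation with the enal.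

**Step 11**
Reactants: 17 epoxy Weinreb amide
Product: 18 methyl (2Z,4R,6R,7R,9S,10Z)-4-[(tert-butyldimethylsilyl)oxy]-6,7-epoxy-6,10-dimethyl-9-{[(2R)-2-methylbutanoyl]oxy}-12-oxo-2-[(trimethylsilyl)methyl]dodeca-2,10-dienoate
Conditions: Cp2Zr(H)Cl (1.5 equiv), THF, rt, 20 min; wet silica gel
Reagents that add atoms: none
Why: Schwartz-reagent reduction of a tertiary amide stops at the aldehyde and spares the three esters, the epoxide and the silanes; the Z geometry is kept and the enal is used crude.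

**Step 12**
Reactants: 18 Z-enal allylsilane
Product: 20 methyl (2Z,4R,6R,7R,9S,10Z)-2-(bromomethyl)-4-[(tert-butyldimethylsilyl)oxy]-6,7-epoxy-6,10-dimethyl-9-{[(2R)-2-methylbutanoyl]oxy}-12-oxododeca-2,10-dienoate, via secondary allylic bromide 19 (not isolated)
Conditions: NBS, propylene oxide, MeCN, −20 → 0 °C, dark; then LiBr (10 mol%), rt
Reagents that add atoms: N-bromosuccinimide (O=C1CCC(=O)N1Br)
Why: Electrophilic bromodesilylation (SE2') of the allylsilane, now the only π-nucleophile, followed by bromide-catalysed SN2' shift to the conjugated primary bromide.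

**Step 13**
Reactants: 20 bromo enal
Product: 22 (4Z)-8β-[(tert-butyldimethylsilyl)oxy]-1β,10α-epoxy-3β-[(2R)-2-methylbutanoyloxy]germacra-4,11(13)-dien-12,6α-olide, via seco hydroxy ester 21 (not isolated)
Conditions: CrCl2 (8 equiv), THF/DMF, slow addition of 20 to 2 mM, rt
Reagents that add atoms: none
Why: Intramolecular Nozaki–Hiyama-type (chromium Barbier) allylation, the ring closure used for germacranolides. The allylchromium equilibrates to the E form and adds through a chair transition state to give the anti adduct, which lactonises to the trans (6α,12) lactone. The C8 silyloxy centre is expected to direct attack to give H-7α, setting C6 (R) and C7; only the C6 alkoxide is free to lactonise.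

**Step 14**
Reactants: 22 silyl ether lactone
Product: 23 (4Z)-1β,10α-epoxy-8β-hydroxy-3β-[(2R)-2-methylbutanoyloxy]germacra-4,11(13)-dien-12,6α-olide
Conditions: TBAF, AcOH (1:1), THF, 0 °C → rt
Reagents that add atoms: none
Why: Buffered fluoride desilylation; without free alkoxide the lactone does not migrate to O8 and the epoxide and methylene lactone survive.

**Step 15**
Reactants: 24 (E)-2-methylbut-2-en-1-ol
Product: 25 [(2R,3R)-2,3-dimethyloxiran-2-yl]methanol
Conditions: Ti(OiPr)4 (10 mol%), D-(−)-diethyl tartrate (12 mol%), t-BuOOH, 4 Å molecular sieves, CH2Cl2, −20 °C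
Reagents that add atoms: tert-butyl hydroperoxide (CC(C)(C)OO)
Why: Sharpless asymmetric epoxidation; the D-tartrate delivers oxygen to the face that gives the (2R,3R)-epoxy alcohol, and the E alkene fixes the cis methyl groups.

**Step 16**
Reactants: 25 epoxy alcohol
Product: 26 (2S,3R)-2,3-dimethyloxirane-2-carboxylic acid
Conditions: TEMPO (20 mol%), PhI(OAc)2 (2.2 equiv), MeCN/H2O, rt
Reagents that add atoms: water (O)
Why: Oxoammonium (TEMPO/PhI(OAc)2) oxidation of the primary alcohol to the acid under near-neutral conditions; the centres are unchanged (the C2 descriptor changes only by priority).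

**Step 17**
Reactants: 23 8β-hydroxy lactone; 26 epoxy acid
Product: 27 (4Z)-1β,10α-epoxy-8β-[(2S,3R)-2,3-dimethyloxirane-2-carbonyloxy]-3β-[(2R)-2-methylbutanoyloxy]germacra-4,11(13)-dien-12,6α-olide (target)
Conditions: 2-methyl-6-nitrobenzoic anhydride (MNBA), Et3N, DMAP, CH2Cl2, rt
Reagents that add atoms: none
Why: Shiina mixed-anhydride esterification couples a hindered acid to a hindered secondary alcohol without acid, so both oxiranes and the methylene lactone survive; no stereocentre is affected.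

**Compound list**
1 | 4-methylfuran-2(5H)-one | CC1=CC(=O)OC1 | starting material
2 | geranyl bromide, (2E)-1-bromo-3,7-dimethylocta-2,6-diene | CC(C)=CCC/C(C)=C/CBr | starting material
3 | (S)-5-[(2E)-3,7-dimethylocta-2,6-dien-1-yl]-4-methylfuran-2(5H)-one | CC1=CC(=O)O[C@H]1C/C=C(\C)CCC=C(C)C | intermediate
4 | (2Z,4S,6E)-4-hydroxy-N-methoxy-N,3,7,11-tetramethyldodeca-2,6,10-trienamide | CON(C)C(=O)/C=C(/C)[C@@H](O)C/C=C(\C)CCC=C(C)C | intermediate
5 | tiglic acid | C/C=C(\C)C(=O)O | starting material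
6 | (R)-2-methylbutanoic acid | CC[C@@H](C)C(=O)O | intermediate
7 | (2Z,4S,6E)-1-[methoxy(methyl)amino]-3,7,11-trimethyl-1-oxododeca-2,6,10-trien-4-yl (2R)-2-methylbutanoate | CON(C)C(=O)/C=C(/C)[C@@H](OC(=O)[C@H](C)CC)C/C=C(\C)CCC=C(C)C | intermediate
8 | 10,11-epoxide of 7 (both epimers at C10) | CON(C)C(=O)/C=C(/C)[C@@H](OC(=O)[C@H](C)CC)C/C=C(\C)CCC1OC1(C)C | intermediate
9 | (2Z,4S,6E)-1-[methoxy(methyl)amino]-3,7-dimethyl-1,10-dioxodeca-2,6-dien-4-yl (2R)-2-methylbutanoate | CON(C)C(=O)/C=C(/C)[C@@H](OC(=O)[C@H](C)CC)C/C=C(\C)CCC=O | intermediate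
10 | trimethyl phosphonoacetate | COC(=O)CP(=O)(OC)OC | starting material
11 | (iodomethyl)trimethylsilane | C[Si](C)(C)CI | starting material
12 | methyl 2-(dimethoxyphosphoryl)-3-(trimethylsilyl)propanoate (racemic) | COC(=O)C(C[Si](C)(C)C)P(=O)(OC)OC | intermediate
13 | (2Z,4S,6E,9R)-9-(anilinooxy)-1-[methoxy(methyl)amino]-3,7-dimethyl-1,10-dioxodeca-2,6-dien-4-yl (2R)-2-methylbutanoate | CON(C)C(=O)/C=C(/C)[C@@H](OC(=O)[C@H](C)CC)C/C=C(\C)C[C@@H](ONc1ccccc1)C=O | intermediate
14 | methyl (2Z,4R,6E,9S,10Z)-4-(anilinooxy)-12-[methoxy(methyl)amino]-6,10-dimethyl-9-{[(2R)-2-methylbutanoyl]oxy}-12-oxo-2-[(trimethylsilyl)methyl]dodeca-2,6,10-trienoate | CON(C)C(=O)/C=C(/C)[C@@H](OC(=O)[C@H](C)CC)C/C=C(\C)C[C@@H](ONc1ccccc1)/C=C(/C(=O)OC)C[Si](C)(C)C | intermediate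
15 | 4-hydroxy analogue of 14 (2Z,4R,6E,9S,10Z) | CON(C)C(=O)/C=C(/C)[C@@H](OC(=O)[C@H](C)CC)C/C=C(\C)C[C@@H](O)/C=C(/C(=O)OC)C[Si](C)(C)C | intermediate
16 | 4-[(tert-butyldimethylsilyl)oxy] analogue of 15 (2Z,4R,6E,9S,10Z) | CON(C)C(=O)/C=C(/C)[C@@H](OC(=O)[C@H](C)CC)C/C=C(\C)C[C@@H](O[Si](C)(C)C(C)(C)C)/C=C(/C(=O)OC)C[Si](C)(C)C | intermediate
17 | methyl (2Z,4R,6R,7R,9S,10Z)-4-[(tert-butyldimethylsilyl)oxy]-6,7-epoxy-12-[methoxy(methyl)amino]-6,10-dimethyl-9-{[(2R)-2-methylbutanoyl]oxy}-12-oxo-2-[(trimethylsilyl)methyl]dodeca-2,10-dienoate | CON(C)C(=O)/C=C(/C)[C@@H](OC(=O)[C@H](C)CC)C[C@H]1O[C@]1(C)C[C@@H](O[Si](C)(C)C(C)(C)C)/C=C(/C(=O)OC)C[Si](C)(C)C | intermediate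
18 | methyl (2Z,4R,6R,7R,9S,10Z)-4-[(tert-butyldimethylsilyl)oxy]-6,7-epoxy-6,10-dimethyl-9-{[(2R)-2-methylbutanoyl]oxy}-12-oxo-2-[(trimethylsilyl)methyl]dodeca-2,10-dienoate | O=C/C=C(/C)[C@@H](OC(=O)[C@H](C)CC)C[C@H]1O[C@]1(C)C[C@@H](O[Si](C)(C)C(C)(C)C)/C=C(/C(=O)OC)C[Si](C)(C)C | intermediate
19 | methyl (4R,6R,7R,9S,10Z)-3-bromo-4-[(tert-butyldimethylsilyl)oxy]-6,7-epoxy-6,10-dimethyl-9-{[(2R)-2-methylbutanoyl]oxy}-2-methylidene-12-oxododec-10-enoate (C3 epimers) | O=C/C=C(/C)[C@@H](OC(=O)[C@H](C)CC)C[C@H]1O[C@]1(C)C[C@@H](O[Si](C)(C)C(C)(C)C)C(Br)C(=C)C(=O)OC | intermediate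
20 | methyl (2Z,4R,6R,7R,9S,10Z)-2-(bromomethyl)-4-[(tert-butyldimethylsilyl)oxy]-6,7-epoxy-6,10-dimethyl-9-{[(2R)-2-methylbutanoyl]oxy}-12-oxododeca-2,10-dienoate | O=C/C=C(/C)[C@@H](OC(=O)[C@H](C)CC)C[C@H]1O[C@]1(C)C[C@@H](O[Si](C)(C)C(C)(C)C)/C=C(/C(=O)OC)CBr | intermediate
21 | methyl (4Z)-8β-[(tert-butyldimethylsilyl)oxy]-1β,10α-epoxy-6α-hydroxy-3β-[(2R)-2-methylbutanoyloxy]germacra-4,11(13)-dien-12-oate (formed as its chromium alkoxide) | C=C(C(=O)OC)[C@H]1[C@H](O)/C=C(/C)[C@@H](OC(=O)[C@H](C)CC)C[C@H]2O[C@]2(C)C[C@H]1O[Si](C)(C)C(C)(C)C | intermediate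
22 | (4Z)-8β-[(tert-butyldimethylsilyl)oxy]-1β,10α-epoxy-3β-[(2R)-2-methylbutanoyloxy]germacra-4,11(13)-dien-12,6α-olide | C=C1C(=O)O[C@@H]2/C=C(/C)[C@@H](OC(=O)[C@H](C)CC)C[C@H]3O[C@]3(C)C[C@@H](O[Si](C)(C)C(C)(C)C)[C@@H]12 | intermediate
23 | (4Z)-1β,10α-epoxy-8β-hydroxy-3β-[(2R)-2-methylbutanoyloxy]germacra-4,11(13)-dien-12,6α-olide | C=C1C(=O)O[C@@H]2/C=C(/C)[C@@H](OC(=O)[C@H](C)CC)C[C@H]3O[C@]3(C)C[C@@H](O)[C@@H]12 | intermediate
24 | (E)-2-methylbut-2-en-1-ol | C/C=C(\C)CO | starting material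
25 | [(2R,3R)-2,3-dimethyloxiran-2-yl]methanol | OC[C@@]1(C)O[C@@H]1C | intermediate
26 | (2S,3R)-2,3-dimethyloxirane-2-carboxylic acid | OC(=O)[C@@]1(C)O[C@@H]1C | intermediate
27 | CNP0265335.4, (1R,3S,6R,7R,8R,10R,4Z)-1,10-epoxy-8-[(2S,3R)-2,3-dimethyloxirane-2-carbonyloxy]-3-[(2R)-2-methylbutanoyloxy]germacra-4,11(13)-dien-12,6-olide | C=C1C(=O)O[C@@H]2/C=C(/C)[C@@H](OC(=O)[C@H](C)CC)C[C@H]3O[C@]3(C)C[C@@H](OC(=O)[C@@]3(C)O[C@@H]3C)[C@@H]12 | target

**Totals**
Total step count: 17. Longest linear sequence: 13 steps (1, 2, 4, 5, 7, 8, 9, 10, 11, 12, 13, 14, 17).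

**Three steps most likely to fail**

Step 1 (the new phase-transfer γ-alkylation; risks are α- or O-alkylation, low ee and racemisation of 3). Fallback with known chemistry, setting out from 1 and 2 and coming back at 3: silylate 1 (TBSOTf, Et3N) to tert-butyl(dimethyl)[(4-methylfuran-2-yl)oxy]silane F1. Alkylate F1 with 2 under silver promotion (AgOCOCF3, CH2Cl2), which is γ-selective, to racemic 5-geranyl-4-methylfuran-2(5H)-one F2. Deprotonate with LiN(iPr)2 and protonate kinetically at the α-carbon (AcOH, −78 °C) to the deconjugated 5-geranyl-4-methylfuran-2(3H)-one F3. Isomerise F3 by cinchona-alkaloid-catalysed asymmetric proton transfer (a known route to γ-alkyl butenolides) to 3.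

Step 5 (site selectivity between the terminal alkene and the C1=C10 alkene). Fallback that fixes the aldehyde before the chain is assembled, setting out from 2 and 1 and coming back at 9: ozonise 2 (O3, CH2Cl2, −78 °C; Me2S), where the allylic bromide deactivates the neighbouring alkene, to (E)-6-bromo-4-methylhex-4-enal F4. Protect it as (E)-1-bromo-6,6-dimethoxy-3-methylhex-2-ene F5 (HC(OMe)3, PPTS). Alkylate 1 with F5 under the step-1 conditions to (S)-5-[(2E)-6,6-dimethoxy-3-methylhex-2-en-1-yl]-4-methylfuran-2(5H)-one F6. Open as in step 2 to (2Z,4S,6E)-4-hydroxy-N,10,10-trimethoxy-N,3,7-trimethyldeca-2,6-dienamide F7. Esterify with 6 as in step 4 to (2Z,4S,6E)-10,10-dimethoxy-1-[methoxy(methyl)amino]-3,7-dimethyl-1-oxodeca-2,6-dien-4-yl (2R)-2-methylbutanoate F8. Hydrolyse the acetal (PPTS, acetone/H2O) to 9.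

Step 13 (ten-membered ring closure: oligomerisation, wrong C6/C7 diastereomer, or reduction of the bromide; it also depends on the untested bromodesilylation of step 12). Fallback that avoids both the bromide and chromium, setting out from 18 and coming back at 22: fluoride-triggered intramolecular Hosomi–Sakurai allylation of the allylsilane onto the enal (Bu4N Ph3SiF2, THF, 1 mM, −20 °C), the alkoxide closing the lactone in the same flask. It runs through an open transition state and makes no new compound (F0).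

**Further compounds**
F1 | step 1 | tert-butyl(dimethyl)[(4-methylfuran-2-yl)oxy]silane | Cc1coc(O[Si](C)(C)C(C)(C)C)c1
F2 | step 1 | racemic 5-[(2E)-3,7-dimethylocta-2,6-dien-1-yl]-4-methylfuran-2(5H)-one | CC1=CC(=O)OC1C/C=C(\C)CCC=C(C)C
F3 | step 1 | 5-[(2E)-3,7-dimethylocta-2,6-dien-1-yl]-4-methylfuran-2(3H)-one | CC1=C(C/C=C(\C)CCC=C(C)C)OC(=O)C1
F4 | step 5 | (E)-6-bromo-4-methylhex-4-enal | O=CCC/C(C)=C/CBr
F5 | step 5 | (E)-1-bromo-6,6-dimethoxy-3-methylhex-2-ene | COC(OC)CC/C(C)=C/CBr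
F6 | step 5 | (S)-5-[(2E)-6,6-dimethoxy-3-methylhex-2-en-1-yl]-4-methylfuran-2(5H)-one | CC1=CC(=O)O[C@H]1C/C=C(\C)CCC(OC)OC
F7 | step 5 | (2Z,4S,6E)-4-hydroxy-N,10,10-trimethoxy-N,3,7-trimethyldeca-2,6-dienamide | CON(C)C(=O)/C=C(/C)[C@@H](O)C/C=C(\C)CCC(OC)OC
F8 | step 5 | (2Z,4S,6E)-10,10-dimethoxy-1-[methoxy(methyl)amino]-3,7-dimethyl-1-oxodeca-2,6-dien-4-yl (2R)-2-methylbutanoate | CON(C)C(=O)/C=C(/C)[C@@H](OC(=O)[C@H](C)CC)C/C=C(\C)CCC(OC)OC
F0 | step 13 | none | none
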